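**Compound numbers used throughout:** 1 dotriacontanoic acid; 2 dotriacontanoyl chloride; 3 2-methylresorcinol; 4 1-(2,4-dihydroxy-3-methylphenyl)ethanone; 5 pivaloyl chloride; 6 4-acetyl-3-hydroxy-2-methylphenyl pivalate; 7 6-acetyl-2-methyl-3-(pivaloyloxy)phenyl dotriacontanoate; 8 3-hydroxy-2-methyl-4-(3-oxotetratriacontanoyl)phenyl pivalate; 9 2-hentriacontyl-8-methyl-4-oxo-4H-chromen-7-yl pivalate; 10 its 5-trifluoroacetate (formed in the flask); 11 2-hentriacontyl-5-hydroxy-8-methyl-4-oxo-4H-chromen-7-yl pivalate; 12 the target.

## Analysis of the target

The target 12 is a 4H-chromen-4-one: a benzene ring A fused to a 4-pyranone, with hydroxyls on C5 and C7, a methyl on C8 and an unbranched C31 chain on C2 (C41H70O4). It has no stereocentre and no double-bond geometry, so the problem is one of regiochemistry on ring A and of handling a wax-like chain. The sensitive sites are the acidic 7-hydroxyl, the chelated 5-hydroxyl and the electrophilic C2 of the pyranone: base can open the pyranone to a 1,3-diketone, and once a free 5-hydroxyl is present, reclosure on O5 would move the methyl from C8 to C6. The chain rules the physical behaviour, so its intermediates must be kept warm in THF, toluene or chlorinated solvents, and cold polar media are avoided. What makes the synthesis hard is that ring A is a C-methylphloroglucinol in which the two oxygens flanking the acyl carbon C4a are nearly alike, and closing the pyranone on the wrong one gives the 6-methyl isomer. The strategy rests on two features: O7–C7, C8–CH3 and C8a–O1 together are the pattern of mirror-symmetric 2-methylresorcinol 3, whose two open ring positions are equivalent, and the third oxygen sits on C5, peri to the C4 carbonyl, the one C–H of ring A that a metal bound to that carbonyl can reach through a five-membered metallacycle. Ring A is therefore built with two oxygens only and the C5 oxygen is put in last.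

## Retrosynthetic reasoning

**12 from 11 (O7–acyl bond).** The last bond cut is the ester bond between O7 and the pivaloyl carbon. It is cut there because O7 has to be masked through every earlier step, and an ester is the one kind of mask that survives the acidic, oxidising medium of the preceding step while also withdrawing electron density from ring A. The forward step has to take a hindered aryl ester off a chromone that now carries a free 5-hydroxyl without opening the pyranone. A mild basic methanolysis is chosen, and the 7-phenoxide that it sets free protects C2 by donating into the C4 carbonyl.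

**11 from 9 (C5–O bond).** This is the disconnection on which the route stands. It is placed at C5 because C5–H is peri to the C4 carbonyl: a metal held by that oxygen reaches C5 through a five-membered metallacycle and can reach no other C–H (C3 would need a four-membered ring, C6 is out of range, C8 carries the methyl). Ordinary electrophilic chemistry on 9 would go to C6, next to O7, so only chelation can deliver an oxygen to C5. The gain is that ring A of 9 has only two oxygens with the methyl between them, which is the pattern of symmetric 3, so the 6-methyl/8-methyl question never arises. The forward reaction has to oxidise one arene C–H in the presence of an ester, a benzylic methyl, the enol-ether-like C3–H and a C31 chain, and it must stop after one oxygen.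

**9 from 8 (O1–C2 bond).** The pyranone is opened between O1 and C2 to the 1,3-diketone 8. This is the classical disconnection of a 2-alkylchromone, and it is preferred to a cut of the C2–chain bond because the chain then arrives together with C2 as one carboxylic acid. In the forward sense an acid-catalysed cyclodehydration is needed that leaves the aryl pivalate alone. Since 8 has only one free phenolic hydroxyl next to the ketone, only one pyranone can form.

**8 from 7, and 7 from 6 and 2 (C2–C3 bond, then the O–acyl bond).** The C2–C3 bond of the diketone is cut in the sense of an O-to-C acyl shift, which leads to the aryl ester 7 and then to 6 and the acid chloride 2, itself made from acid 1. The bond is formed by intramolecular transfer and not by an intermolecular Claisen condensation, because an enolisable C32 ester would self-condense and would have to be used in excess, whereas the tethered enolate finds the acyl group through a six-membered transition state. The forward steps must acylate a chelated, flanked hydroxyl and then move the acyl group with a base that does not touch the pivalate.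

**6 from 4 and 5 (O–pivaloyl bond).** The pivalate is disconnected early, at the stage of the aryl methyl ketone. Placed there it does double duty: it keeps O7 out of the acylation and rearrangement, and it is already the acid-stable, electron-withdrawing group that the oxygenation wants, so no protecting group has to be exchanged. The forward step relies on the difference between the two hydroxyls of 4: the one para to the acetyl group is free and more acidic, the one ortho to it is chelated and flanked on both sides.

**4 from 3 (C4a–C4 bond).** Finally the aryl–acetyl bond is cut, which gives 3. Both ring positions of 3 that are open to electrophiles are equivalent, each ortho to one hydroxyl and para to the other, so a Friedel–Crafts acetylation can give only one monoketone. The methyl is thereby locked between the two oxygens that become O7 and O1 before any ring is formed.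

## Alternatives that were turned down

**Alternative 1: Nitrile oxide cycloaddition, isoxazole as a masked 1,3-diketone.**
- **Disconnection and key step:** the pyranone is cut at C3–C4 and at the oxygen on C2. The hindered aryl nitrile oxide A1 (2-(benzyloxy)-4,6-dimethoxy-3-methylbenzonitrile oxide) and the terminal alkyne A2 (tritriacont-1-yne) would combine in a [3+2] cycloaddition to the 3-aryl-5-alkylisoxazole A3. Its N–O bond is later broken reductively to unveil the diketone, after which benzyl removal, cyclodehydration and cleavage of two methyl ethers follow.
- **For:** addition of a nitrile oxide to a terminal alkyne is dependably regioselective for the 3,5-disubstituted isoxazole. A nitrile oxide flanked by two ortho substituents such as A1 resists dimerisation, no strong base meets the chain, and A3 is a sturdy intermediate. On the certainty of its key bond formation this alternative is stronger than a C–H oxygenation.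
- **Against:** A1 must come from a benzaldehyde-type precursor in which three ring oxygens are already told apart, with the benzyl ether on the hydroxyl next to the methyl. The 6-methyl/8-methyl problem is thus moved to an early selective alkylation, not removed. A2 is not a catalogue compound and must be assembled by acetylide alkylation with a C31 electrophile. At least three operations still follow A3.
- **Comparison:** the chosen route answers the regiochemical question by the symmetry of 3 instead of by protecting-group differentiation, draws its chain from the commercial acid 1 and needs eight steps in all, at the price of a riskier key step.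

**Alternative 2: Aryne insertion into a long-chain ynoic acid.**
- **Disconnection and key step:** both aryl bonds of the pyranone, O1–C8a and C4–C4a, are removed together with O1–C2. Fluoride would release the aryne A5 (3,5-dimethoxy-6-methylbenzyne) from the ortho-silyl aryl triflate A4 (3,5-dimethoxy-2-methyl-6-(trimethylsilyl)phenyl trifluoromethanesulfonate). The carboxylate of A6 (tetratriacont-2-ynoic acid) would add through oxygen, the aryl anion would take over the acyl group, and the resulting phenoxide would close the ring by conjugate addition to the ynone, giving the chromone dimethyl ether A7 in one flask.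
- **For:** it is the most convergent plan; the whole bicyclic skeleton with the chain arrives in one operation. The methoxy group next to the aryne biases oxygen attack toward the remote aryne carbon, which is the correct one. On convergence it beats the chosen route.
- **Against:** the correct aryne carbon is also the one flanked by the methyl, so sterics oppose the electronic bias and a constitutional isomer with the carbonyl next to the methyl can form. A4 is a pentasubstituted benzene that needs a multistep synthesis of its own from a differentiated trioxygenated toluene. A6 must be made by carboxylating a C33 alkyne, and A7 still needs both methyl ethers cleaved.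
- **Comparison:** the chosen route gives up convergence but starts from three stock chemicals, fixes the methyl position by symmetry and leaves only one ester to remove at the end.

**Alternative 3: Decarboxylative radical attachment of the chain.**
- **Disconnection and key step:** the only bond cut is C2–C1′ between ring and chain. Under visible light, with a ruthenium polypyridyl photocatalyst and a tertiary amine as reductant, the N-(acyloxy)phthalimide A8 made from acid 1 would fragment to a primary C31 alkyl radical. This adds to C2 of the chromone-3-carboxylic acid A9 (5,7-dimethoxy-8-methyl-4-oxo-4H-chromene-3-carboxylic acid), and decarboxylation of the adduct gives the chromanone A10, racemic at C2.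
- **For:** the chain is introduced last from the same acid 1, so this plan is the most modular and would be the better one if a series of chain lengths were wanted. The conditions are mild, and the C2 stereocentre of A10 does not matter because it disappears again.
- **Against:** the addition is reductive, so A10 lies one oxidation level below the target and a dehydrogenation must be added before the two ether cleavages. A9 needs ring construction, formylation at C3 and oxidation on a trioxygenated ring that again raises the 6-methyl/8-methyl question. An unstabilised primary radical on a C31 chain, in the polar media such photochemistry prefers, is prone to simple reduction and poor solubility.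
- **Comparison:** the chosen route brings the chain in by a redox-neutral acylation, needs no correction of oxidation level and is shorter, though it cannot vary the chain as late.

Key step: step 7

**Assumption:** compounds 1, 3 and 5 are bought. Because the C31 chain makes every later intermediate wax-like, all steps from compound 2 on are run warm enough, in THF, toluene or chlorinated solvent, to keep the material in solution.

## Route

Step 1
Reactants: 1 dotriacontanoic acid
Product: 2 dotriacontanoyl chloride
Conditions: (COCl)2, DMF (cat.), toluene, 50 °C
Reagents that add atoms: oxalyl chloride, ClC(=O)C(=O)Cl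
Why: Acid chloride formation through the chloroiminium species from DMF and oxalyl chloride; warm toluene dissolves the C32 acid and all by-products leave as gases, so 2 can be used crude.

Step 2
Reactants: 3 2-methylresorcinol
Product: 4 1-(2,4-dihydroxy-3-methylphenyl)ethanone
Conditions: AcOH, ZnCl2, 140 °C
Reagents that add atoms: acetic acid, CC(=O)O
Why: Nencki-type Friedel–Crafts acetylation; C4 and C6 of 3 are equivalent by symmetry and each is ortho to one hydroxyl and para to the other, so only one monoketone can form, and the acetyl group then deactivates the ring toward a second acylation.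

Step 3
Reactants: 4 1-(2,4-dihydroxy-3-methylphenyl)ethanone; 5 pivaloyl chloride
Product: 6 4-acetyl-3-hydroxy-2-methylphenyl pivalate
Conditions: Et3N, CH2Cl2, 0 °C
Reagents that add atoms: none
Why: Chemoselective O-acylation; the hydroxyl para to the acetyl group is free and the more acidic one, whereas the ortho hydroxyl is hydrogen-bonded to the carbonyl and flanked by methyl and acetyl, so one equivalent of the bulky acid chloride should react at the para oxygen only.

Step 4
Reactants: 6 4-acetyl-3-hydroxy-2-methylphenyl pivalate; 2 dotriacontanoyl chloride
Product: 7 6-acetyl-2-methyl-3-(pivaloyloxy)phenyl dotriacontanoate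
Conditions: Et3N, DMAP (cat.), CH2Cl2, 0 → 40 °C
Reagents that add atoms: none
Why: DMAP-catalysed esterification through the acylpyridinium ion; the unbranched acyl group is small enough to reach the chelated, flanked phenol once the amine has broken its hydrogen bond.

Step 5
Reactants: 7 6-acetyl-2-methyl-3-(pivaloyloxy)phenyl dotriacontanoate
Product: 8 3-hydroxy-2-methyl-4-(3-oxotetratriacontanoyl)phenyl pivalate
Conditions: NaH, THF, 0 → 50 °C; then aq. HCl
Reagents that add atoms: none
Why: Baker–Venkataraman rearrangement; the methyl ketone enolate attacks the neighbouring ester carbonyl through a six-membered transition state, the phenoxide is expelled and the 1,3-diketone is held as its enolate until acidification. The hindered pivalate on the meta oxygen is out of intramolecular reach and a non-nucleophilic base is used, in line with the classical rearrangement of 2,4-diacyloxyacetophenones, which keeps the 4-ester.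

Step 6
Reactants: 8 3-hydroxy-2-methyl-4-(3-oxotetratriacontanoyl)phenyl pivalate
Product: 9 2-hentriacontyl-8-methyl-4-oxo-4H-chromen-7-yl pivalate
Conditions: p-TsOH·H2O (cat.), toluene, reflux (Dean–Stark)
Reagents that add atoms: none
Why: Acid-catalysed cyclodehydration of an o-hydroxyaryl 1,3-diketone; the phenolic oxygen adds to the chain ketone, the hemiketal loses water to the 4-pyranone, azeotropic removal of water drives it, and anhydrous acid leaves the aryl pivalate intact.

Step 7
Reactants: 9 2-hentriacontyl-8-methyl-4-oxo-4H-chromen-7-yl pivalate
Product: 11 2-hentriacontyl-5-hydroxy-8-methyl-4-oxo-4H-chromen-7-yl pivalate, via 5-(trifluoroacetoxy)chromone 10 (not isolated)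
Conditions: [Ru(p-cymene)Cl2]2 (5 mol %), PhI(OCOCF3)2 (2 equiv), CF3CO2H/(CF3CO)2O/ClCH2CH2Cl, 80 °C; then H2O, THF, rt
Reagents that add atoms: [bis(trifluoroacetoxy)iodo]benzene, O=C(O[I](OC(=O)C(F)(F)F)c1ccccc1)C(F)(F)F; trifluoroacetic acid, OC(=O)C(F)(F)F (the two exchange trifluoroacetate; one carboxylate oxygen stays on C5)
Why: In the acid medium the chloride ligands of the precatalyst are exchanged for trifluoroacetate, the C4 carbonyl oxygen of 9 binds the divalent ruthenium centre, and a carboxylate-assisted concerted metalation–deprotonation at C5–H gives a five-membered ruthenacycle (Ru–C5–C4a–C4–O). PhI(OCOCF3)2 oxidises this to a tetravalent ruthenium aryl trifluoroacetate, and C–O reductive elimination forms the C5–O bond as the aryl trifluoroacetate 10 and returns divalent ruthenium; water then hydrolyses the labile trifluoroacetate to the phenol 11 while the hindered pivalate stays. The closest known reaction type is the ketone-directed, ruthenium-catalysed ortho C–H oxygenation of aryl ketones with hypervalent iodine or persulfate oxidants, which has been run at C5 of chromones, flavones and xanthones, so the reaction type is established on this substrate class. No ring is closed and no stereocentre is formed; the only cyclic species is the transient metallacycle. The selectivity needed is C5 over C6, C3 and the benzylic methyl: the ketone can deliver the metal only to C5 (C3 would need a four-membered chelate, C8 is blocked), whereas the pivaloyl carbonyl could reach C6 only through a larger six-membered chelate from a much less basic oxygen. Over-oxidation is held back because the product leaves the cycle as the electron-poor ester 10, because the 7-pivalate lowers the electron density of ring A, and because the pyranone is protonated in this medium, which also shields C3 from the electrophilic iodine reagent. The chlorinated co-solvent is there to keep the C31 chain in solution at 80 °C.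

Step 8
Reactants: 11 2-hentriacontyl-5-hydroxy-8-methyl-4-oxo-4H-chromen-7-yl pivalate
Product: 12 2-hentriacontyl-5,7-dihydroxy-8-methyl-4H-chromen-4-one
Conditions: K2CO3, MeOH/THF (1:2), 40 °C; then aq. HCl
Reagents that add atoms: none
Why: Base-mediated methanolysis of an activated aryl ester whose leaving phenoxide is conjugated to the C4 carbonyl; the 7-phenoxide set free donates into the pyranone and so shields C2 from methoxide, which should keep the ring closed and the methyl on C8, and THF keeps the chain dissolved.

## Compound list

1 | dotriacontanoic acid | CCCCCCCCCCCCCCCCCCCCCCCCCCCCCCCC(=O)O | starting material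
2 | dotriacontanoyl chloride | CCCCCCCCCCCCCCCCCCCCCCCCCCCCCCCC(=O)Cl | intermediate
3 | 2-methylresorcinol (2-methylbenzene-1,3-diol) | Cc1c(O)cccc1O | starting material
4 | 1-(2,4-dihydroxy-3-methylphenyl)ethanone | CC(=O)c1ccc(O)c(C)c1O | intermediate
5 | pivaloyl chloride (2,2-dimethylpropanoyl chloride) | CC(C)(C)C(=O)Cl | starting material
6 | 4-acetyl-3-hydroxy-2-methylphenyl pivalate | CC(=O)c1ccc(OC(=O)C(C)(C)C)c(C)c1O | intermediate
7 | 6-acetyl-2-methyl-3-(pivaloyloxy)phenyl dotriacontanoate | CCCCCCCCCCCCCCCCCCCCCCCCCCCCCCCC(=O)Oc1c(C(C)=O)ccc(OC(=O)C(C)(C)C)c1C | intermediate
8 | 3-hydroxy-2-methyl-4-(3-oxotetratriacontanoyl)phenyl pivalate (drawn as the diketo form) | CCCCCCCCCCCCCCCCCCCCCCCCCCCCCCCC(=O)CC(=O)c1ccc(OC(=O)C(C)(C)C)c(C)c1O | intermediate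
9 | 2-hentriacontyl-8-methyl-4-oxo-4H-chromen-7-yl pivalate | CCCCCCCCCCCCCCCCCCCCCCCCCCCCCCCc1cc(=O)c2ccc(OC(=O)C(C)(C)C)c(C)c2o1 | intermediate
10 | 2-hentriacontyl-8-methyl-4-oxo-5-(trifluoroacetoxy)-4H-chromen-7-yl pivalate | CCCCCCCCCCCCCCCCCCCCCCCCCCCCCCCc1cc(=O)c2c(OC(=O)C(F)(F)F)cc(OC(=O)C(C)(C)C)c(C)c2o1 | intermediate
11 | 2-hentriacontyl-5-hydroxy-8-methyl-4-oxo-4H-chromen-7-yl pivalate | CCCCCCCCCCCCCCCCCCCCCCCCCCCCCCCc1cc(=O)c2c(O)cc(OC(=O)C(C)(C)C)c(C)c2o1 | intermediate
12 | 2-hentriacontyl-5,7-dihydroxy-8-methyl-4H-chromen-4-one | CCCCCCCCCCCCCCCCCCCCCCCCCCCCCCCc1cc(=O)c2c(O)cc(O)c(C)c2o1 | target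

## Step count and risk

Total step count: 8. Longest linear sequence: 7 steps (3 → 12, steps 2 to 8); the acid chloride branch (step 1) joins at step 4.

**Step 7 (key step).**
- **What may go wrong:** the catalyst may not turn over because the wax-like substrate separates from the fluorinated acid phase. Undirected oxidation by the iodine reagent (at C6, at C3 or at the benzylic methyl), or direction by the pivaloyl carbonyl to C6, would then take over. Over-oxidation of ring A once the first oxygen is in place is the second concern.
- **Fallback (gives up C–H oxygenation and carries the C5 oxygen from the start):** it sets out from acid chloride 2 and returns at target 12.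
  - 2,4,6-Trihydroxytoluene F1 is acetylated (AcOH, ZnCl2) to 1-(2,4,6-trihydroxy-3-methylphenyl)ethanone F2.
  - Two equivalents of dimethyl sulfate with K2CO3 in acetone should methylate O4 (the most acidic, unchelated hydroxyl) and O6 (the less hindered of the two chelated ones), leaving the hydroxyl between methyl and acetyl free, to give 1-(2-hydroxy-4,6-dimethoxy-3-methylphenyl)ethanone F3.
  - Acylation with 2 (Et3N, DMAP) gives 2-acetyl-3,5-dimethoxy-6-methylphenyl dotriacontanoate F4.
  - Baker–Venkataraman rearrangement (NaH, THF) gives 1-(2-hydroxy-4,6-dimethoxy-3-methylphenyl)tetratriacontane-1,3-dione F5.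
  - Acid cyclodehydration gives 2-hentriacontyl-5,7-dimethoxy-8-methyl-4H-chromen-4-one F6, in which the methyl position is locked because only one hydroxyl was free.
  - BBr3 in CH2Cl2 then cleaves both methyl ethers to 12.
  - The weak point moves to the regioselectivity of the partial methylation of F2 to F3, which is the 6-methyl/8-methyl problem that the main route avoids.

**Step 5.**
- **What may go wrong:** loss or intermolecular transfer of the pivaloyl group while enolate and phenoxide are present, or loss of the long acyl group from oxygen (ketene-type elimination or attack by adventitious hydroxide) before it has migrated to carbon. Both are made worse by the slow, heterogeneous deprotonation of a wax-like substrate.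
- **Fallback (takes the pivalate out of the basic steps):** it sets out from 4 and returns at 9.
  - The free hydroxyl para to the acetyl group of 4 is protected with chloromethyl methyl ether and i-Pr2NEt as 1-[2-hydroxy-4-(methoxymethoxy)-3-methylphenyl]ethanone F7.
  - Acylation with 2 gives 6-acetyl-3-(methoxymethoxy)-2-methylphenyl dotriacontanoate F8.
  - The rearrangement, now with nothing base-labile on the ring, gives 1-[2-hydroxy-4-(methoxymethoxy)-3-methylphenyl]tetratriacontane-1,3-dione F9.
  - HCl in MeOH/THF at 60 °C closes the pyranone and removes the acetal in the same operation, giving 2-hentriacontyl-7-hydroxy-8-methyl-4H-chromen-4-one F10.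
  - Acid chloride 5 with Et3N and DMAP pivaloylates O7 to give 9.
  - The cost is one extra step.

**Step 8.**
- **What may go wrong:** the pivalate, flanked by the C8 methyl, may be cleaved only slowly. During the longer exposure methoxide can add to C2 and open the pyranone, and because the 5-hydroxyl is now free the ring can reclose on O5, which moves the methyl from C8 to C6.
- **Fallback (changes the O7 group to one removed without base):** it sets out from 9 and returns at 12.
  - Methanolysis of 9 (K2CO3, MeOH/THF) is safe at this stage, since without a 5-hydroxyl an opened ring can only close back to the same chromone. It gives the 7-hydroxychromone F10 already met in the fallback to step 5.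
  - Iodomethane and K2CO3 in acetone give 2-hentriacontyl-7-methoxy-8-methyl-4H-chromen-4-one F11.
  - The oxygenation of step 7, run on F11, gives 2-hentriacontyl-7-methoxy-8-methyl-4-oxo-4H-chromen-5-yl trifluoroacetate F12 in the flask and, after hydrolysis, 2-hentriacontyl-5-hydroxy-7-methoxy-8-methyl-4H-chromen-4-one F13.
  - BBr3 in CH2Cl2 then cleaves the methyl ether under Lewis-acidic conditions to 12.
  - The methoxy group makes ring A more electron-rich in the oxidation, which is why the ester is preferred in the main route.

## Further compounds

F1 | step 7 | 2,4,6-trihydroxytoluene | Cc1c(O)cc(O)cc1O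
F2 | step 7 | 1-(2,4,6-trihydroxy-3-methylphenyl)ethanone | CC(=O)c1c(O)cc(O)c(C)c1O
F3 | step 7 | 1-(2-hydroxy-4,6-dimethoxy-3-methylphenyl)ethanone | COc1cc(OC)c(C(C)=O)c(O)c1C
F4 | step 7 | 2-acetyl-3,5-dimethoxy-6-methylphenyl dotriacontanoate | CCCCCCCCCCCCCCCCCCCCCCCCCCCCCCCC(=O)Oc1c(C(C)=O)c(OC)cc(OC)c1C
F5 | step 7 | 1-(2-hydroxy-4,6-dimethoxy-3-methylphenyl)tetratriacontane-1,3-dione | CCCCCCCCCCCCCCCCCCCCCCCCCCCCCCCC(=O)CC(=O)c1c(OC)cc(OC)c(C)c1O
F6 | step 7 | 2-hentriacontyl-5,7-dimethoxy-8-methyl-4H-chromen-4-one | CCCCCCCCCCCCCCCCCCCCCCCCCCCCCCCc1cc(=O)c2c(OC)cc(OC)c(C)c2o1
F7 | step 5 | 1-[2-hydroxy-4-(methoxymethoxy)-3-methylphenyl]ethanone | COCOc1ccc(C(C)=O)c(O)c1C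
F8 | step 5 | 6-acetyl-3-(methoxymethoxy)-2-methylphenyl dotriacontanoate | CCCCCCCCCCCCCCCCCCCCCCCCCCCCCCCC(=O)Oc1c(C(C)=O)ccc(OCOC)c1C
F9 | step 5 | 1-[2-hydroxy-4-(methoxymethoxy)-3-methylphenyl]tetratriacontane-1,3-dione | CCCCCCCCCCCCCCCCCCCCCCCCCCCCCCCC(=O)CC(=O)c1ccc(OCOC)c(C)c1O
F10 | step 5 | 2-hentriacontyl-7-hydroxy-8-methyl-4H-chromen-4-one | CCCCCCCCCCCCCCCCCCCCCCCCCCCCCCCc1cc(=O)c2ccc(O)c(C)c2o1
F11 | step 8 | 2-hentriacontyl-7-methoxy-8-methyl-4H-chromen-4-one | CCCCCCCCCCCCCCCCCCCCCCCCCCCCCCCc1cc(=O)c2ccc(OC)c(C)c2o1
F12 | step 8 | 2-hentriacontyl-7-methoxy-8-methyl-4-oxo-4H-chromen-5-yl trifluoroacetate | CCCCCCCCCCCCCCCCCCCCCCCCCCCCCCCc1cc(=O)c2c(OC(=O)C(F)(F)F)cc(OC)c(C)c2o1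
F13 | step 8 | 2-hentriacontyl-5-hydroxy-7-methoxy-8-methyl-4H-chromen-4-one | CCCCCCCCCCCCCCCCCCCCCCCCCCCCCCCc1cc(=O)c2c(O)cc(OC)c(C)c2o1
A1 | alternative 1 | 2-(benzyloxy)-4,6-dimethoxy-3-methylbenzonitrile oxide | [O-][N+]#Cc1c(OC)cc(OC)c(C)c1OCc1ccccc1
A2 | alternative 1 | tritriacont-1-yne | CCCCCCCCCCCCCCCCCCCCCCCCCCCCCCCC#C
A3 | alternative 1 | 3-[2-(benzyloxy)-4,6-dimethoxy-3-methylphenyl]-5-hentriacontylisoxazole | CCCCCCCCCCCCCCCCCCCCCCCCCCCCCCCc1cc(-c2c(OC)cc(OC)c(C)c2OCc2ccccc2)no1
A4 | alternative 2 | 3,5-dimethoxy-2-methyl-6-(trimethylsilyl)phenyl trifluoromethanesulfonate | COc1cc(OC)c([Si](C)(C)C)c(OS(=O)(=O)C(F)(F)F)c1C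
A5 | alternative 2 | 3,5-dimethoxy-6-methylbenzyne | COC1=CC(OC)=C(C)C#C1
A6 | alternative 2 | tetratriacont-2-ynoic acid | CCCCCCCCCCCCCCCCCCCCCCCCCCCCCCCC#CC(=O)O
A7 | alternative 2 | 2-hentriacontyl-5,7-dimethoxy-8-methyl-4H-chromen-4-one | CCCCCCCCCCCCCCCCCCCCCCCCCCCCCCCc1cc(=O)c2c(OC)cc(OC)c(C)c2o1
A8 | alternative 3 | 1,3-dioxoisoindolin-2-yl dotriacontanoate | CCCCCCCCCCCCCCCCCCCCCCCCCCCCCCCC(=O)ON1C(=O)c2ccccc2C1=O
A9 | alternative 3 | 5,7-dimethoxy-8-methyl-4-oxo-4H-chromene-3-carboxylic acid | COc1cc(OC)c(C)c2occ(C(=O)O)c(=O)c12
A10 | alternative 3 | 2-hentriacontyl-5,7-dimethoxy-8-methylchroman-4-one (racemic at C2) | CCCCCCCCCCCCCCCCCCCCCCCCCCCCCCCC1CC(=O)c2c(OC)cc(OC)c(C)c2O1
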